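**Retrosynthetic overview**

1. The last disconnection is a global acid hydrolysis of four MOM ethers and one dioxolane from the fully protected diaryl ester 12.
2. The key disconnection cuts ester 12 on both sides of its carbonyl carbon, at C1'(ring B)–C(=O) and at O–CH2(ring A), into the aryllithium from bromide 4, CO2 (9) and benzylic bromide 8.
3. The feature the plan rests on: the single carbon that links ring B C1' to the benzylic oxygen of ring A is at the oxidation level of CO2, and the two unsubstituted ring carbons of atranol (C3 and C5) are mirror-equivalent, so one bromination marks C1' without ambiguity. On ring A only the C6 methyl is ortho to the ester, so only it is laterally lithiated.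
4. Ring B piece 4 comes from atranol by bromination, MOM protection and dioxolane formation under aprotic Noyori conditions, chosen because MOM ethers ortho to the formyl group are not expected to survive a Brønsted-acid acetalisation. Ring A piece 8 comes from atraric acid by MOM protection and lateral lithiation–bromination.
5. No ring is formed at any stage; rings A and B are bought intact as atraric acid and atranol.

Key step: step 6

Remark on the chemistry: the target has no stereogenic element, so no stereocontrol is needed. Ring A is the methyl benzoate ring (C1–C6) and ring B the formyl-bearing acyl ring (C1'–C6').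

**Route**

Step 1
Reactants: 1 atranol (2,6-dihydroxy-4-methylbenzaldehyde)
Product: 2 3-bromo-2,6-dihydroxy-4-methylbenzaldehyde
Conditions: NBS (1.0 equiv), MeCN, −20 → 0 °C, dark
Reagents that add atoms: N-bromosuccinimide, BrN1C(=O)CCC1=O
Why: Electrophilic aromatic bromination; the only open ring carbons, C3 and C5, are equivalent and activated ortho/para by the two hydroxyls, so one equivalent of NBS at low temperature should give a single monobromide, the first bromine slowing a second substitution.

Step 2
Reactants: 2 3-bromo-2,6-dihydroxy-4-methylbenzaldehyde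
Product: 3 3-bromo-2,6-bis(methoxymethoxy)-4-methylbenzaldehyde
Conditions: NaH (2.4 equiv), MOMCl (2.6 equiv), DMF, 0 °C → rt
Reagents that add atoms: chloromethyl methyl ether (MOMCl), COCCl
Why: Williamson-type O-alkylation of the sodium bis-phenoxide with the very reactive chloromethyl ether should cap both hydrogen-bonded oxygens, including the one flanked by bromine, and the acid-free medium leaves the aldehyde untouched.

Step 3
Reactants: 3 3-bromo-2,6-bis(methoxymethoxy)-4-methylbenzaldehyde
Product: 4 2-[3-bromo-2,6-bis(methoxymethoxy)-4-methylphenyl]-1,3-dioxolane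
Conditions: Me3SiOCH2CH2OSiMe3 (2 equiv), Me3SiOTf (5 mol %), CH2Cl2, −78 → −30 °C; pyridine quench; chromatography on Et3N-deactivated silica
Reagents that add atoms: 1,2-bis(trimethylsilyloxy)ethane, C[Si](C)(C)OCCO[Si](C)(C)C
Why: Noyori acetalisation; the silyl triflate activates the aldehyde oxygen at low temperature and the bis-silyl glycol closes the dioxolane under aprotic, kinetically controlled conditions, so the ortho MOM ethers, which a Brønsted-acid Dean–Stark acetalisation would strip, should be kept.

Step 4
Reactants: 5 atraric acid (methyl 2,4-dihydroxy-3,6-dimethylbenzoate)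
Product: 6 methyl 2,4-bis(methoxymethoxy)-3,6-dimethylbenzoate
Conditions: NaH (2.5 equiv), MOMCl (2.8 equiv), DMF, 0 °C → rt
Reagents that add atoms: chloromethyl methyl ether (MOMCl), COCCl
Why: Williamson-type O-alkylation of the bis-phenoxide; the strong base is needed for the ester-chelated, methyl-flanked C2 hydroxyl, and the methyl ester is inert to NaH and to MOMCl.

Step 5
Reactants: 6 methyl 2,4-bis(methoxymethoxy)-3,6-dimethylbenzoate
Product: 8 methyl 6-(bromomethyl)-2,4-bis(methoxymethoxy)-3-methylbenzoate, via benzylic organolithium 7 (not isolated)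
Conditions: LiN(i-Pr)2 (1.15 equiv), THF, −78 °C; then cannulated into BrCl2C–CCl2Br (1.5 equiv), THF, −78 °C; NH4Cl quench at −78 °C
Reagents that add atoms: 1,2-dibromo-1,1,2,2-tetrachloroethane, BrC(Cl)(Cl)C(Cl)(Cl)Br
Why: Lateral (benzylic) lithiation of an ortho-toluate followed by halophilic bromination; only the C6 methyl is conjugated with the ester, so the extended enolate 7 forms there and takes Br+ from the perhaloethane (which collapses to tetrachloroethene and LiBr), while inverse addition keeps bromide 8 away from unreacted 7 and the 2-OMOM flank hinders Claisen self-condensation.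

Step 6
Reactants: 4 2-[3-bromo-2,6-bis(methoxymethoxy)-4-methylphenyl]-1,3-dioxolane; 9 carbon dioxide; 8 methyl 6-(bromomethyl)-2,4-bis(methoxymethoxy)-3-methylbenzoate
Product: 12 methyl 6-({[3-(1,3-dioxolan-2-yl)-2,4-bis(methoxymethoxy)-6-methylbenzoyl]oxy}methyl)-2,4-bis(methoxymethoxy)-3-methylbenzoate, via aryllithium 10 (not isolated), via lithium carboxylate 11 (not isolated)
Conditions: t-BuLi (titrated, 2.0 equiv per 4), THF, −78 °C; CO2 (dry gas, excess), −78 → 0 °C, then Ar purge; 8 (0.8 equiv) in DMF, n-Bu4NI (10 mol %), 0 → 40 °C
Reagents that add atoms: none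
Why: Bromine–lithium exchange with two equivalents of t-BuLi (the second destroys the tert-butyl bromide) gives aryllithium 10, held by the ortho OMOM oxygen, which adds to CO2 to form the C1'–carbonyl bond; once DMF and catalytic iodide are added, lithium carboxylate 11 displaces bromide from the primary benzylic carbon of 8 by SN2 and so forms the O–CH2 bond. The closest known chemistry is carboxylation of an organolithium followed by in situ O-alkylation of the carboxylate salt with a reactive halide, two standard reactions run here in one flask. No ring is closed and no stereocentre is created. The step needs chemoselectivity: no carbanion may remain when 8 enters, which is secured by exact titration of t-BuLi, an excess of CO2 and a purge before the bromide is added, so that only the carboxylate oxygen, a good nucleophile even between two ortho substituents, meets the methyl ester and the bromide. Regiochemistry is settled beforehand, because the bromine of 4 sits on one of the two symmetry-equivalent carbons of atranol. Working through the carboxylate salt also avoids the free ortho-MOM benzoic acid, which would cleave its own acetals, and avoids a ring A benzylic alcohol, which would lactonise to a phthalide.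

Step 7
Reactants: 12 methyl 6-({[3-(1,3-dioxolan-2-yl)-2,4-bis(methoxymethoxy)-6-methylbenzoyl]oxy}methyl)-2,4-bis(methoxymethoxy)-3-methylbenzoate
Product: 13 methyl 6-{[(3-formyl-2,4-dihydroxy-6-methylbenzoyl)oxy]methyl}-2,4-dihydroxy-3-methylbenzoate (target)
Conditions: 3 M aq. HCl, THF/MeOH (1:2), 45 °C
Reagents that add atoms: water, O
Why: Acid-catalysed acetal hydrolysis through oxocarbenium ions removes the four MOM ethers and the dioxolane together; methanol traps the methoxymethyl cations as dimethoxymethane so the freed resorcinol rings are not hydroxymethylated, and the two 2,6-disubstituted aryl esters and the meta-oxygenated benzylic C–O bond should resist acidolysis.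

**Compound list**

1 | atranol (2,6-dihydroxy-4-methylbenzaldehyde) | Cc1cc(O)c(C=O)c(O)c1 | starting material
2 | 3-bromo-2,6-dihydroxy-4-methylbenzaldehyde | Cc1cc(O)c(C=O)c(O)c1Br | intermediate
3 | 3-bromo-2,6-bis(methoxymethoxy)-4-methylbenzaldehyde | Cc1cc(OCOC)c(C=O)c(OCOC)c1Br | intermediate
4 | 2-[3-bromo-2,6-bis(methoxymethoxy)-4-methylphenyl]-1,3-dioxolane | Cc1cc(OCOC)c(C2OCCO2)c(OCOC)c1Br | intermediate
5 | atraric acid (methyl 2,4-dihydroxy-3,6-dimethylbenzoate) | COC(=O)c1c(C)cc(O)c(C)c1O | starting material
6 | methyl 2,4-bis(methoxymethoxy)-3,6-dimethylbenzoate | COC(=O)c1c(C)cc(OCOC)c(C)c1OCOC | intermediate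
7 | methyl 6-(lithiomethyl)-2,4-bis(methoxymethoxy)-3-methylbenzoate (benzylic organolithium, not isolated) | COC(=O)c1c(C[Li])cc(OCOC)c(C)c1OCOC | intermediate
8 | methyl 6-(bromomethyl)-2,4-bis(methoxymethoxy)-3-methylbenzoate | COC(=O)c1c(CBr)cc(OCOC)c(C)c1OCOC | intermediate
9 | carbon dioxide | O=C=O | starting material
10 | [3-(1,3-dioxolan-2-yl)-2,4-bis(methoxymethoxy)-6-methylphenyl]lithium (aryllithium, not isolated) | Cc1cc(OCOC)c(C2OCCO2)c(OCOC)c1[Li] | intermediate
11 | lithium 3-(1,3-dioxolan-2-yl)-2,4-bis(methoxymethoxy)-6-methylbenzoate (not isolated) | Cc1cc(OCOC)c(C2OCCO2)c(OCOC)c1C(=O)[O-].[Li+] | intermediate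
12 | methyl 6-({[3-(1,3-dioxolan-2-yl)-2,4-bis(methoxymethoxy)-6-methylbenzoyl]oxy}methyl)-2,4-bis(methoxymethoxy)-3-methylbenzoate | COC(=O)c1c(COC(=O)c2c(C)cc(OCOC)c(C3OCCO3)c2OCOC)cc(OCOC)c(C)c1OCOC | intermediate
13 | methyl 6-{[(3-formyl-2,4-dihydroxy-6-methylbenzoyl)oxy]methyl}-2,4-dihydroxy-3-methylbenzoate | COC(=O)c1c(COC(=O)c2c(C)cc(O)c(C=O)c2O)cc(O)c(C)c1O | target

**Step count**

Total: 7 steps. Longest linear sequence: 5 steps (steps 1, 2, 3, 6, 7); the ring A branch (steps 4 and 5) joins at step 6.

**Steps most likely to fail**

Step 6 (three-component union). Carboxylation may be incomplete, or stray alkyllithium may survive as a competing carboxylate, so that a carbanion attacks the methyl ester or the benzylic bromide of 8. The aggregated lithium carboxylate may also alkylate too slowly, leaving 8 to decompose. The fallback separates the two bond formations; it sets out from 4 and comes back at 12. Bromide 4 is exchanged and carboxylated as in step 6, but the mixture is then poured into cold aqueous NaH2PO4 (about pH 5). The acid 3-(1,3-dioxolan-2-yl)-2,4-bis(methoxymethoxy)-6-methylbenzoic acid F1 is extracted quickly and used at once, so that no organometallic species is left. In a second flask F1 is deprotonated with Cs2CO3 in DMF and the cesium carboxylate is alkylated with 8 at room temperature, which should give 12.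

Step 5 (lateral lithiation–bromination). The benzylic anion may be alkylated by freshly formed bromide (bibenzyl coupling), may add to the ester of a second molecule, or may be brominated twice after proton exchange. The fallback replaces the bromide by a halide that is inert toward the anion and is activated only in the coupling flask; it sets out from 6 and comes back at 12. Anion 7 is made as before and quenched with hexachloroethane, a positive-chlorine donor, to give methyl 6-(chloromethyl)-2,4-bis(methoxymethoxy)-3-methylbenzoate F2, a much poorer SN2 partner for 7 than the bromide. F2 then takes the place of 8 in step 6, with n-Bu4NI (20 mol %) in DMF turning it over as the benzylic iodide, and the lithium carboxylate 11 should give 12.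

Step 3 (dioxolane formation beside MOM ethers). The silyl triflate may exchange or remove the ortho MOM ethers, or the hindered, electron-rich aldehyde may acetalise incompletely. The fallback carries the formyl carbon at the alcohol oxidation level, which needs no acid before the end; it sets out from 3 and comes back at 13.
- Aldehyde 3 is reduced with NaBH4 in THF/MeOH at 0 °C to [3-bromo-2,6-bis(methoxymethoxy)-4-methylphenyl]methanol F3.
- F3 is silylated (TBSCl, imidazole, DMF) to {[3-bromo-2,6-bis(methoxymethoxy)-4-methylphenyl]methoxy}(tert-butyl)dimethylsilane F4. The silyl ether is meta to the carbon that will carry lithium, so no silyl migration is possible.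
- F4, CO2 (9) and bromide 8 are joined under the conditions of step 6 to give methyl 6-({[3-({[tert-butyl(dimethyl)silyl]oxy}methyl)-2,4-bis(methoxymethoxy)-6-methylbenzoyl]oxy}methyl)-2,4-bis(methoxymethoxy)-3-methylbenzoate F5.
- Bu4NF buffered with AcOH in THF frees methyl 6-({[3-(hydroxymethyl)-2,4-bis(methoxymethoxy)-6-methylbenzoyl]oxy}methyl)-2,4-bis(methoxymethoxy)-3-methylbenzoate F6.
- MnO2 in CH2Cl2 oxidises the benzylic alcohol to methyl 6-({[3-formyl-2,4-bis(methoxymethoxy)-6-methylbenzoyl]oxy}methyl)-2,4-bis(methoxymethoxy)-3-methylbenzoate F7.
- The acid treatment of step 7 on F7 removes the four MOM ethers and should give 13.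

**Further compounds**

F1 | step 6 | 3-(1,3-dioxolan-2-yl)-2,4-bis(methoxymethoxy)-6-methylbenzoic acid | Cc1cc(OCOC)c(C2OCCO2)c(OCOC)c1C(=O)O
F2 | step 5 | methyl 6-(chloromethyl)-2,4-bis(methoxymethoxy)-3-methylbenzoate | COC(=O)c1c(CCl)cc(OCOC)c(C)c1OCOC
F3 | step 3 | [3-bromo-2,6-bis(methoxymethoxy)-4-methylphenyl]methanol | Cc1cc(OCOC)c(CO)c(OCOC)c1Br
F4 | step 3 | {[3-bromo-2,6-bis(methoxymethoxy)-4-methylphenyl]methoxy}(tert-butyl)dimethylsilane | Cc1cc(OCOC)c(CO[Si](C)(C)C(C)(C)C)c(OCOC)c1Br
F5 | step 3 | methyl 6-({[3-({[tert-butyl(dimethyl)silyl]oxy}methyl)-2,4-bis(methoxymethoxy)-6-methylbenzoyl]oxy}methyl)-2,4-bis(methoxymethoxy)-3-methylbenzoate | COC(=O)c1c(COC(=O)c2c(C)cc(OCOC)c(CO[Si](C)(C)C(C)(C)C)c2OCOC)cc(OCOC)c(C)c1OCOC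
F6 | step 3 | methyl 6-({[3-(hydroxymethyl)-2,4-bis(methoxymethoxy)-6-methylbenzoyl]oxy}methyl)-2,4-bis(methoxymethoxy)-3-methylbenzoate | COC(=O)c1c(COC(=O)c2c(C)cc(OCOC)c(CO)c2OCOC)cc(OCOC)c(C)c1OCOC
F7 | step 3 | methyl 6-({[3-formyl-2,4-bis(methoxymethoxy)-6-methylbenzoyl]oxy}methyl)-2,4-bis(methoxymethoxy)-3-methylbenzoate | COC(=O)c1c(COC(=O)c2c(C)cc(OCOC)c(C=O)c2OCOC)cc(OCOC)c(C)c1OCOC
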